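**Retrosynthetic overview**

1. Target ⇒ 2-(benzofuranylmethyl)-4-[(Z)-cinnamyl]-5-methoxyphenol. The cyclohexadienone stays an arene until the last step, where a reagent-controlled para-methoxylative dearomatisation sets C4 as (R).
2. That phenol ⇒ (Z)-obtustyrene + a neoflavonoid-type C6–C(Ph)–C2 unit. The furan O1–C2 bond and the CH2–aryl bond are made in one flask, as in the presumed biogenesis: the phenolic oxygen closes onto the central carbon of the C3 chain of a dalbergione-type precursor, and the electrophilic terminal carbon is captured ortho to the OH of the cinnamylphenol. An alkyne supplies the oxidation level.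
3. Neoflavonoid unit ⇒ cearoin (methoxyhydroquinone + benzoic acid), mono-silylated, + ethynyl Grignard. (Z)-Obtustyrene ⇒ 3-methoxyphenol + cinnamyl alcohol, then E→Z photoisomerisation.
4. Ring order: both benzene rings are bought; the furan ring is the only ring built (key step); the dienone ring arises last by dearomatisation.

Assumption: the stereocentre written [C@@] is (R) (CIP order OMe > C5(OMe)= > C3H= > CH2), and the natural product is taken to arise from a 4-methoxydalbergione-type neoflavonoid and (Z)-obtustyrene.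

Handling: 12 and 13 are kept at or below room temperature and away from acid, since 4-allyl cyclohexadienones can undergo Cope or dienone–phenol rearrangement.

**Route**

Step 1
Reactants: 1 3-methoxyphenol (3 equiv); 2 (E)-cinnamyl alcohol
Product: 3 (E)-obtustyrene [3-methoxy-4-[(2E)-3-phenylprop-2-en-1-yl]phenol]
Conditions: 5% aq. citric acid, ascorbic acid (cat.), 60 °C, 24 h; chromatography
Reagents that add atoms: none
Why: Acid-catalysed Friedel–Crafts C-allylation in which the cinnamyl cation is captured at its unsubstituted terminus para to OH (E geometry kept, water the only co-product); excess 1 suppresses dialkylation and the 6-cinnamyl regioisomer is removed by chromatography.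

Step 2
Reactants: 3 (E)-obtustyrene
Product: 4 (Z)-obtustyrene [3-methoxy-4-[(2Z)-3-phenylprop-2-en-1-yl]phenol]
Conditions: fac-Ir(ppy)3 (1 mol%), degassed MeCN, 450 nm LEDs, rt; AgNO3–SiO2 chromatography
Reagents that add atoms: none
Why: Triplet-sensitised contra-thermodynamic E→Z isomerisation, in which energy transfer from excited tris(2-phenylpyridinato)iridium is efficient to the planar E-styrene but not to the twisted Z-styrene, so the photostationary state is Z-rich (about 9:1 expected) and the 1,3-diarylpropene triplet relaxes by C=C rotation instead of di-π-methane rearrangement.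

Step 3
Reactants: 5 2-methoxybenzene-1,4-diol (methoxyhydroquinone); 6 benzoic acid
Product: 7 cearoin [(2,5-dihydroxy-4-methoxyphenyl)(phenyl)methanone]
Conditions: BF3·OEt2 (solvent), 90 °C, 3 h; then aq. NaOAc
Reagents that add atoms: none
Why: Friedel–Crafts C-acylation (O-acylation then Fries-type migration in the BF3 medium) at the most activated site, para to OMe and ortho to OH, giving the chelated ortho-hydroxy ketone with water as the only co-product.

Step 4
Reactants: 7 cearoin
Product: 8 {5-[tert-butyl(dimethyl)silyl]oxy-2-hydroxy-4-methoxyphenyl}(phenyl)methanone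
Conditions: TBSCl (1.05 equiv), imidazole (2 equiv), CH2Cl2, 0 °C
Reagents that add atoms: tert-butyldimethylsilyl chloride, CC(C)(C)[Si](C)(C)Cl
Why: Chemoselective O-silylation, because the 2-OH is hydrogen-bonded to the ketone and shielded by the benzoyl group, so only the free 5-OH reacts; this group later masks the easily oxidised benzofuran-5-ol.

Step 5
Reactants: 8 silylated cearoin
Product: 9 rac-4-{[tert-butyl(dimethyl)silyl]oxy}-2-(1-hydroxy-1-phenylprop-2-yn-1-yl)-5-methoxyphenol
Conditions: HC≡CMgBr (3 equiv), THF, 0 °C to rt; pH 7 phosphate buffer; used promptly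
Reagents that add atoms: ethynylmagnesium bromide, C#C[Mg]Br
Why: Grignard 1,2-addition in which the first equivalent forms the magnesium phenoxide (acetylene escapes) and the chelated ketone then takes up the acetylide, giving a racemic tertiary propargylic alcohol whose stereocentre is erased in step 6.

Step 6
Reactants: 9 propargylic alcohol; 4 (Z)-obtustyrene (1.3 equiv)
Product: 11 2-[(5-{[tert-butyl(dimethyl)silyl]oxy}-6-methoxy-3-phenyl-1-benzofuran-2-yl)methyl]-5-methoxy-4-[(2Z)-3-phenylprop-2-en-1-yl]phenol, via methylidene-dihydrobenzofuranol 10 (not isolated)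
Conditions: AuCl (5 mol%), K2CO3 (10 mol%), MeCN, rt, 1 h; then 4, (PhO)2P(O)OH (30 mol%), −20 to 0 °C
Reagents that add atoms: none
Why: Proposed new method: gold-catalysed 5-exo-dig cycloisomerisation of the ortho-hydroxyaryl propargylic alcohol gives enol ether 10, whose tertiary, doubly benzylic allylic OH ionises under mild acid to a benzofuran-2-ylmethyl cation that C6 of 4 (ortho to OH, para to OMe) captures at the exocyclic carbon in an SN1′ Friedel–Crafts alkylation that aromatises the furan and loses only water; the closest known reactions are the metal-catalysed cycloisomerisation of 2-(1-hydroxyprop-2-ynyl)phenols and the acid-catalysed allylic substitution of the resulting 2-methylene-2,3-dihydrobenzofuran-3-ols by O-nucleophiles, and cyclising before adding acid avoids the competing propargyl-cation/allene pathway to 2H-chromenes.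

Step 7
Reactants: 11 silyl-protected benzofuranylmethyl phenol
Product: 13 (4R)-2-[(5-hydroxy-6-methoxy-3-phenyl-1-benzofuran-2-yl)methyl]-4,5-dimethoxy-4-[(2Z)-3-phenylprop-2-en-1-yl]cyclohexa-2,5-dien-1-one, via silyl-protected dienone 12 (not isolated)
Conditions: (R,R)-ArI(OAc)2 [Ar = 2,6-bis{[(2R)-1-(mesitylamino)-1-oxopropan-2-yl]oxy}phenyl] (1.0 equiv), MeOH/CH2Cl2 3:1, −40 °C; then KHF2 (3 equiv), 0 °C to rt
Reagents that add atoms: methanol, CO
Why: Proposed new method: ligand exchange of the phenol on the C2-symmetric trivalent-iodine reagent gives an aryloxy(aryl)iodane whose two lactamide arms shield one face, methanol adds at C4 (para, giving the vinylogous-ester dienone) on the open face as the aryl iodide leaves and so sets (R), and KHF2 in the same methanol then cleaves only the aryl silyl ether; the closest known reactions are the PhI(OAc)2/MeOH para-dearomatisation of 4-alkylphenols and chiral aryl iodide mediated hydroxylative dearomatisation to para-quinols, the facial sense cannot be predicted, so the product is checked by chiral SFC and ECD and the (S,S)-reagent from (R)-lactate is used if the (R,R)-reagent gives the antipode.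

**Compound list**

1 | 3-methoxyphenol | COc1cccc(O)c1 | starting material
2 | (E)-cinnamyl alcohol | OC/C=C/c1ccccc1 | starting material
3 | (E)-obtustyrene, 3-methoxy-4-[(2E)-3-phenylprop-2-en-1-yl]phenol | COc1cc(O)ccc1C/C=C/c1ccccc1 | intermediate
4 | (Z)-obtustyrene, 3-methoxy-4-[(2Z)-3-phenylprop-2-en-1-yl]phenol | COc1cc(O)ccc1C/C=C\c1ccccc1 | intermediate
5 | 2-methoxybenzene-1,4-diol | COc1cc(O)ccc1O | starting material
6 | benzoic acid | OC(=O)c1ccccc1 | starting material
7 | cearoin, (2,5-dihydroxy-4-methoxyphenyl)(phenyl)methanone | COc1cc(O)c(cc1O)C(=O)c1ccccc1 | intermediate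
8 | {5-[tert-butyl(dimethyl)silyl]oxy-2-hydroxy-4-methoxyphenyl}(phenyl)methanone | COc1cc(O)c(cc1O[Si](C)(C)C(C)(C)C)C(=O)c1ccccc1 | intermediate
9 | rac-4-{[tert-butyl(dimethyl)silyl]oxy}-2-(1-hydroxy-1-phenylprop-2-yn-1-yl)-5-methoxyphenol (racemate) | COc1cc(O)c(cc1O[Si](C)(C)C(C)(C)C)C(O)(C#C)c1ccccc1 | intermediate
10 | rac-5-{[tert-butyl(dimethyl)silyl]oxy}-6-methoxy-2-methylidene-3-phenyl-2,3-dihydro-1-benzofuran-3-ol (racemate, not isolated) | COc1cc2OC(=C)C(O)(c3ccccc3)c2cc1O[Si](C)(C)C(C)(C)C | intermediate
11 | 2-[(5-{[tert-butyl(dimethyl)silyl]oxy}-6-methoxy-3-phenyl-1-benzofuran-2-yl)methyl]-5-methoxy-4-[(2Z)-3-phenylprop-2-en-1-yl]phenol | COc1cc(O)c(Cc2oc3cc(OC)c(O[Si](C)(C)C(C)(C)C)cc3c2-c2ccccc2)cc1C/C=C\c1ccccc1 | intermediate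
12 | (4R)-2-[(5-{[tert-butyl(dimethyl)silyl]oxy}-6-methoxy-3-phenyl-1-benzofuran-2-yl)methyl]-4,5-dimethoxy-4-[(2Z)-3-phenylprop-2-en-1-yl]cyclohexa-2,5-dien-1-one (not isolated) | COC1=CC(=O)C(Cc2oc3cc(OC)c(O[Si](C)(C)C(C)(C)C)cc3c2-c2ccccc2)=C[C@@]1(C/C=C\c1ccccc1)OC | intermediate
13 | (4R)-2-[(5-hydroxy-6-methoxy-3-phenyl-1-benzofuran-2-yl)methyl]-4,5-dimethoxy-4-[(2Z)-3-phenylprop-2-en-1-yl]cyclohexa-2,5-dien-1-one | COC1=CC(=O)C(Cc2oc3cc(OC)c(O)cc3c2-c2ccccc2)=C[C@@]1(C/C=C\c1ccccc1)OC | target

**Step count and risks**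

Total steps: 7. Longest linear sequence: 5 (steps 3, 4, 5, 6, 7 from 5 and 6); the other branch is steps 1 and 2.

Step 7 is the most likely to fail. The enantioselectivity of an intermolecular para-methoxylation is unproven, and the doubly activated cinnamyl CH2 can divert the phenoxonium species to a quinone methide. The fallback sets out from 11 and comes back at 13. PhI(OAc)2 in MeOH at 0 °C gives the racemic silyl-protected dienone F1. KHF2 in MeOH gives the racemic target F2. Preparative SFC on a chiral stationary phase then separates 13 from its (4S)-enantiomer F3, so that resolution replaces reagent control.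

Step 6 is the second risk. The one-flask sequence may stall at 10, or the cation may be captured by oxygen or by the Z-alkene of 4. The fallback sets out from 8 and comes back at 11, building the furan by condensation instead of alkyne cycloisomerisation and coupling in a separate operation. Ethyl bromoacetate with K2CO3 in refluxing MeCN, then DBU (O-alkylation, intramolecular aldol, dehydration), gives ethyl 5-{[tert-butyl(dimethyl)silyl]oxy}-6-methoxy-3-phenyl-1-benzofuran-2-carboxylate F4. Reduction with i-Bu2AlH in CH2Cl2 at −78 °C gives (5-{[tert-butyl(dimethyl)silyl]oxy}-6-methoxy-3-phenyl-1-benzofuran-2-yl)methanol F5. A dehydrative Friedel–Crafts benzylation of 4 with this alcohol (Sc(OTf)3 cat., CH2Cl2/HFIP, 0 °C) gives 11.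

Step 2 is the third risk. The photostationary state may be less Z-rich than hoped, and the E/Z separation is laborious. The fallback sets out from 3 and comes back at 4 by stereospecific chemical inversion of the alkene. mCPBA with NaHCO3 in CH2Cl2 at 0 °C gives racemic 3-methoxy-4-{[(2R*,3R*)-3-phenyloxiran-2-yl]methyl}phenol F6. PhMe2SiLi (2.5 equiv, THF, −78 °C to rt, then KOtBu) opens the epoxide anti, and syn-Peterson elimination delivers the Z-alkene 4.

**Further compounds**

F1 | step 7 | rac-2-[(5-{[tert-butyl(dimethyl)silyl]oxy}-6-methoxy-3-phenyl-1-benzofuran-2-yl)methyl]-4,5-dimethoxy-4-[(2Z)-3-phenylprop-2-en-1-yl]cyclohexa-2,5-dien-1-one (racemate) | COC1=CC(=O)C(Cc2oc3cc(OC)c(O[Si](C)(C)C(C)(C)C)cc3c2-c2ccccc2)=CC1(C/C=C\c1ccccc1)OC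
F2 | step 7 | rac-2-[(5-hydroxy-6-methoxy-3-phenyl-1-benzofuran-2-yl)methyl]-4,5-dimethoxy-4-[(2Z)-3-phenylprop-2-en-1-yl]cyclohexa-2,5-dien-1-one (racemate) | COC1=CC(=O)C(Cc2oc3cc(OC)c(O)cc3c2-c2ccccc2)=CC1(C/C=C\c1ccccc1)OC
F3 | step 7 | (4S)-2-[(5-hydroxy-6-methoxy-3-phenyl-1-benzofuran-2-yl)methyl]-4,5-dimethoxy-4-[(2Z)-3-phenylprop-2-en-1-yl]cyclohexa-2,5-dien-1-one | COC1=CC(=O)C(Cc2oc3cc(OC)c(O)cc3c2-c2ccccc2)=C[C@]1(C/C=C\c1ccccc1)OC
F4 | step 6 | ethyl 5-{[tert-butyl(dimethyl)silyl]oxy}-6-methoxy-3-phenyl-1-benzofuran-2-carboxylate | CCOC(=O)c1oc2cc(OC)c(O[Si](C)(C)C(C)(C)C)cc2c1-c1ccccc1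
F5 | step 6 | (5-{[tert-butyl(dimethyl)silyl]oxy}-6-methoxy-3-phenyl-1-benzofuran-2-yl)methanol | OCc1oc2cc(OC)c(O[Si](C)(C)C(C)(C)C)cc2c1-c1ccccc1
F6 | step 2 | rac-3-methoxy-4-{[(2R*,3R*)-3-phenyloxiran-2-yl]methyl}phenol (trans, racemate) | COc1cc(O)ccc1C[C@@H]1O[C@H]1c1ccccc1
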